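Numbering: C1 ketone, C2 =CH, C3 (side carbon C3a), C4 carbinol, C5 oxirane CH, C6 farnesylated oxirane carbon. Two bonds at C6 are cut: C5–C6 of the cyclohexenone and C6–O of the oxirane. The feature used is the triple role of C6, which flanks the C1 carbonyl, joins C5 in the six-membered ring and shares the three-membered ring oxygen with C5. A C6 that acts first as chloro enolate and then as alkyl chloride toward a C5 aldehyde builds both rings and both stereocentres in one reductive operation. The precursor is an open-chain Z-enone aldehyde with a farnesylated C6 gem-dichloride and a di-tert-butylsilylene bridging the C4 and C3a oxygens.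

Key step: step 12

Remark (structure check): in this numbering the target is (4R,5R,6R), with the C4 hydroxyl and the oxirane oxygen on the same ring face. The (S) centre of L-erythrulose maps onto (R)-C4 without inversion. Only the CIP ranking of its two carbon neighbours is reversed once the ketone carbon has become alkene carbon C3.
Remark: fragment atoms carry the target numbers (C1–C6, C3a) from the first step on.
Assumption: commercial L-erythrulose syrup is taken as enantiopure and is dried azeotropically before step 2.

Step 1
Reactants: 1 dichloromethane; 2 (2E,6E)-farnesyl bromide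
Product: 4 (3E,7E)-1,1-dichloro-4,8,12-trimethyltrideca-3,7,11-triene, via dichloromethyllithium 3 (not isolated)
Conditions: LDA, THF, −95 °C; then 2, DMPU, −95 → −70 °C
Reagents that add atoms: none
Why: Alkylation of a lithium halocarbenoid: 3 persists below about −70 °C and should displace the primary allylic bromide of 2 in an SN2 reaction that leaves both E alkenes untouched and delivers the future C6 with both chlorines in place.

Step 2
Reactants: 5 L-erythrulose
Product: 6 3,4-O-isopropylidene-L-erythrulose (1-[(4S)-2,2-dimethyl-1,3-dioxolan-4-yl]-2-hydroxyethanone)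
Conditions: Me2C(OMe)2, acetone, CSA (cat.), rt
Reagents that add atoms: 2,2-dimethoxypropane, COC(C)(C)OC
Why: Acid-catalysed acetonide formation (transketalisation) engages the vicinal C4/C5 diol as the favoured five-membered dioxolane, leaves the C3a hydroxyl free and does not touch the C4 stereocentre.

Step 3
Reactants: 6 3,4-O-isopropylidene-L-erythrulose
Product: 7 2-[(4S)-2,2-dimethyl-1,3-dioxolan-4-yl]-2-oxoethyl acetate
Conditions: Ac2O, pyridine, CH2Cl2, 0 °C
Reagents that add atoms: acetic anhydride, CC(=O)OC(C)=O
Why: Routine O-acetylation under weakly basic conditions; the acetate survives the olefination and the acidic lactonisation and is later removed without a step of its own during the aminolysis of step 7.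

Step 4
Reactants: 7 acetoxy ketone; 8 methyl bis(2,2,2-trifluoroethyl)phosphonoacetate
Product: 10 methyl (2Z)-4-acetoxy-3-[(4R)-2,2-dimethyl-1,3-dioxolan-4-yl]but-2-enoate, via potassium phosphonate carbanion 9 (not isolated)
Conditions: 8, KHMDS, 18-crown-6, THF, −78 °C; then 7, −78 °C
Reagents that add atoms: none
Why: Still–Gennari variant of the Horner–Wadsworth–Emmons olefination: the irreversible, kinetically controlled addition of the trifluoroethyl phosphonate anion to this activated α,α′-dioxygenated ketone should place the ester cis to the larger branched dioxolanyl group (C1 cis to C4), and the cold, weakly basic anion should not enolise the ketone toward C4.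

Step 5
Reactants: 10 Z-enoate acetonide
Product: 12 [(2R)-2-(hydroxymethyl)-5-oxo-2,5-dihydrofuran-3-yl]methyl acetate, via Z-diol ester 11 (not isolated)
Conditions: TFA–H2O, CH2Cl2, 0 °C → rt
Reagents that add atoms: none
Why: Acetonide hydrolysis followed by spontaneous lactonisation: only the Z ester can reach the C4 hydroxyl, so the five-membered ring closure locks the C1/C4 cis geometry, leaves any E isomer behind as a separable open-chain diol ester and singles out the C5 hydroxyl as the only free one.

Step 6
Reactants: 12 butenolide alcohol
Product: 13 [(2R)-5-oxo-2-(triethylsilyloxymethyl)-2,5-dihydrofuran-3-yl]methyl acetate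
Conditions: TESCl, imidazole, CH2Cl2, 0 °C
Reagents that add atoms: chlorotriethylsilane, CC[Si](Cl)(CC)CC
Why: Routine silylation of the single primary alcohol with a base too weak to deprotonate the butenolide at C4; triethylsilyl is chosen because mild acid removes it later in the presence of the silylene.

Step 7
Reactants: 13 TES butenolide acetate
Product: 14 (2Z,4R)-4-hydroxy-3-(hydroxymethyl)-N-methoxy-N-methyl-5-(triethylsilyloxy)pent-2-enamide
Conditions: MeNH(OMe)·HCl, AlMe3 (excess), CH2Cl2, 0 °C → rt; Rochelle salt work-up; used crude
Reagents that add atoms: N,O-dimethylhydroxylamine hydrochloride, CNOC.Cl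
Why: Weinreb aminolysis with the aluminium amide opens the lactone at C1 with retention of the ring-derived Z geometry and, used in excess, converts the acetate into its own Weinreb amide, so that the C3a/C4 1,3-diol is released in one operation by a reagent of low basicity that should leave C4 intact.

Step 8
Reactants: 14 Z-diol Weinreb amide
Product: 15 (2Z)-2-[(4R)-2,2-di-tert-butyl-4-(triethylsilyloxymethyl)-1,3,2-dioxasilinan-5-ylidene]-N-methoxy-N-methylacetamide
Conditions: t-Bu2Si(OTf)2, 2,6-lutidine, CH2Cl2, −78 → 0 °C
Reagents that add atoms: di-tert-butylsilyl bis(trifluoromethanesulfonate), CC(C)(C)[Si](OS(=O)(=O)C(F)(F)F)(OS(=O)(=O)C(F)(F)F)C(C)(C)C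
Why: Cyclic silylene protection of a 1,3-diol, run at once on the crude diol to outrun relactonisation; the six-membered ring is preferred to two separate silyl ethers because it keeps C4–O near the alkene plane, whereas a free C4 silyloxy group next to the C3 substituent would turn pseudo-axial (A1,2 strain) on the nascent carbocycle and favour the wrong C5 epimer.

Step 9
Reactants: 4 farnesyl-CHCl2; 15 silylene Weinreb amide
Product: 18 (1Z,5E,9E)-3,3-dichloro-1-[(4R)-2,2-di-tert-butyl-4-(triethylsilyloxymethyl)-1,3,2-dioxasilinan-5-ylidene]-6,10,14-trimethylpentadeca-5,9,13-trien-2-one, via lithium carbenoid 16 (not isolated), via tetrahedral lithium adduct 17 (not isolated)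
Conditions: 4 (slight excess over base), LDA, THF–Et2O, −95 °C; then 15, −95 → −78 °C; AcOH, −78 °C
Reagents that add atoms: none
Why: Acylation of a lithium halocarbenoid by a Weinreb amide: α-lithiation of the gem-dichloride at −95 °C should outrun loss of HCl, the chelated adduct 17 cannot collapse before the cold quench so that a second addition is excluded, and because C4–O is already blocked the electron-poor ketone can neither close to a lactol nor dehydrate to a furan.

Step 10
Reactants: 18 dichloro enone TES ether
Product: 19 (1Z,5E,9E)-3,3-dichloro-1-[(4R)-2,2-di-tert-butyl-4-(hydroxymethyl)-1,3,2-dioxasilinan-5-ylidene]-6,10,14-trimethylpentadeca-5,9,13-trien-2-one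
Conditions: PPTS (cat.), MeOH–CH2Cl2, 0 °C
Reagents that add atoms: none
Why: Acid-catalysed methanolysis of a silyl ether distinguishes the unhindered primary triethylsilyl group from the bulky six-membered di-tert-butylsilylene, and gem-dichloride, enone and trisubstituted alkenes are inert to PPTS.

Step 11
Reactants: 19 dichloro enone alcohol
Product: 20 (4R,5Z)-2,2-di-tert-butyl-5-[(5E,9E)-3,3-dichloro-6,10,14-trimethyl-2-oxopentadeca-5,9,13-trien-1-ylidene]-1,3,2-dioxasilinane-4-carbaldehyde
Conditions: Dess–Martin periodinane, NaHCO3, CH2Cl2, 0 °C; short filtration, used at once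
Reagents that add atoms: none
Why: Dess–Martin oxidation runs under buffered, nearly neutral conditions without amine base, which should preserve the labile C4–H and the Z alkene, and any hemiketal between C5–OH and the C1 ketone is drained through its open form.

Step 12
Reactants: 20 Z-enone aldehyde with C6 gem-dichloride
Product: 23 (4R,5R,6R)-C3a,C4-O-(di-tert-butylsilylene) derivative of the deacetyl target, via samarium chloro dienolate 21 (not isolated), via samarium chloro aldolate 22 (not isolated)
Conditions: SmI2 (2.0 equiv, titrated, 0.1 M in THF, syringe pump) added to 20 (0.005 M in THF), −78 °C; then → 0 °C; pH 7 phosphate buffer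
Reagents that add atoms: none
Why: Proposed new method: two equivalents of SmI2 cleave one C6–Cl bond of the activated α,α-dichloro ketone, giving samarium(III) chloro dienolate 21, whose C6 adds to the C5 aldehyde in a 6-(enolendo)-exo-trig aldol closure of the carbocycle (22), after which the C5 alkoxide expels the remaining tertiary α-keto chloride from the rear in a 3-exo-tet closure of the oxirane. The closest known reaction types are samarium(II)- or chromium(II)-mediated intramolecular Reformatsky aldol cyclisations of α-halo carbonyl compounds and the intermolecular reductive halo-aldol/Darzens sequence of α,α-dihalo ketones with aldehydes, which have not been merged into one annulation on a dichloro enone aldehyde. C5 is controlled by the bought C4 centre: the silylene ring holds C4–O pseudo-equatorial on the nascent ring, so C6 bonds anti to C4–O (polar Felkin–Anh alignment), and samarium on the enolate oxygen can reach the aldehyde oxygen only when C5–O is axial, which is the face that puts C5–O cis to C4–O. C6 is controlled by C5, because only the aldolate with C6–Cl antiperiplanar to C5–O can close and the oxirane is necessarily cis-fused, while aldolates that cannot reach this alignment on the silylene-locked half-chair should revert by retro-aldol cleavage. The step needs chemoselectivity for the first C–Cl bond over monochloro aldolate, epoxy ketone, aldehyde and γ-oxygenated enone, which the easier reduction of the CCl2–C=O unit, the slow addition of just two equivalents of titrated reagent at −78 °C without proton source, and high dilution (against intermolecular aldol addition) are meant to secure. No Brønsted base is present, so the C4–H, activated by both the aldehyde and the enone, should keep its configuration.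

Step 13
Reactants: 23 silylene-protected epoxy enone
Product: 24 (1R,5R,6R)-5-hydroxy-4-(hydroxymethyl)-1-[(2E,6E)-3,7,11-trimethyldodeca-2,6,10-trienyl]-7-oxabicyclo[4.1.0]hept-3-en-2-one
Conditions: HF·pyridine, pyridine, THF, 0 °C
Reagents that add atoms: none
Why: Fluoride-induced cleavage of the silylene is fast under pyridine-buffered conditions that should not open the carbonyl-deactivated oxirane or protonate the farnesyl alkenes, and the cis C4 hydroxyl cannot attack the oxirane from the rear (no Payne rearrangement).

Step 14
Reactants: 24 epoxy enone diol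
Product: 25 (1R,5R,6R)-4-(acetoxymethyl)-5-hydroxy-1-[(2E,6E)-3,7,11-trimethyldodeca-2,6,10-trienyl]-7-oxabicyclo[4.1.0]hept-3-en-2-one (target)
Conditions: AcCl (1 equiv), 2,4,6-collidine, CH2Cl2, −78 °C
Reagents that add atoms: acetyl chloride, CC(=O)Cl
Why: Chemoselective acylation of a primary in the presence of a secondary alcohol: one equivalent of acetyl chloride with the hindered base collidine at low temperature should acetylate only the unhindered C3a hydroxyl, the C4 hydroxyl being secondary and flanked by the oxirane and the C3 substituent.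

Compound list
1 | dichloromethane | ClCCl | starting material
2 | (2E,6E)-farnesyl bromide | CC(C)=CCC/C(C)=C/CC/C(C)=C/CBr | starting material
3 | dichloromethyllithium | [Li]C(Cl)Cl | intermediate
4 | (3E,7E)-1,1-dichloro-4,8,12-trimethyltrideca-3,7,11-triene | ClC(Cl)C/C=C(\C)CC/C=C(\C)CCC=C(C)C | intermediate
5 | L-erythrulose, (3S)-1,3,4-trihydroxybutan-2-one | OCC(=O)[C@@H](O)CO | starting material
6 | 3,4-O-isopropylidene-L-erythrulose | OCC(=O)[C@@H]1COC(C)(C)O1 | intermediate
7 | 2-[(4S)-2,2-dimethyl-1,3-dioxolan-4-yl]-2-oxoethyl acetate | CC(=O)OCC(=O)[C@@H]1COC(C)(C)O1 | intermediate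
8 | methyl bis(2,2,2-trifluoroethyl)phosphonoacetate | COC(=O)CP(=O)(OCC(F)(F)F)OCC(F)(F)F | starting material
9 | potassium carbanion of 8 | [K+].COC(=O)[CH-]P(=O)(OCC(F)(F)F)OCC(F)(F)F | intermediate
10 | methyl (2Z)-4-acetoxy-3-[(4R)-2,2-dimethyl-1,3-dioxolan-4-yl]but-2-enoate | COC(=O)/C=C(/COC(C)=O)[C@@H]1COC(C)(C)O1 | intermediate
11 | methyl (2Z,4R)-3-(acetoxymethyl)-4,5-dihydroxypent-2-enoate | COC(=O)/C=C(/COC(C)=O)[C@@H](O)CO | intermediate
12 | [(2R)-2-(hydroxymethyl)-5-oxo-2,5-dihydrofuran-3-yl]methyl acetate | CC(=O)OCC1=CC(=O)O[C@H]1CO | intermediate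
13 | [(2R)-5-oxo-2-(triethylsilyloxymethyl)-2,5-dihydrofuran-3-yl]methyl acetate | CC(=O)OCC1=CC(=O)O[C@H]1CO[Si](CC)(CC)CC | intermediate
14 | (2Z,4R)-4-hydroxy-3-(hydroxymethyl)-N-methoxy-N-methyl-5-(triethylsilyloxy)pent-2-enamide | CON(C)C(=O)/C=C(/CO)[C@@H](O)CO[Si](CC)(CC)CC | intermediate
15 | (2Z)-2-[(4R)-2,2-di-tert-butyl-4-(triethylsilyloxymethyl)-1,3,2-dioxasilinan-5-ylidene]-N-methoxy-N-methylacetamide | CON(C)C(=O)/C=C1/CO[Si](C(C)(C)C)(C(C)(C)C)O[C@H]1CO[Si](CC)(CC)CC | intermediate
16 | (3E,7E)-1,1-dichloro-4,8,12-trimethyltrideca-3,7,11-trien-1-yllithium | [Li]C(Cl)(Cl)C/C=C(\C)CC/C=C(\C)CCC=C(C)C | intermediate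
17 | lithium alkoxide of the tetrahedral adduct of 16 and 15 (C1 configuration undefined) | [Li]OC(N(C)OC)(/C=C1/CO[Si](C(C)(C)C)(C(C)(C)C)O[C@H]1CO[Si](CC)(CC)CC)C(Cl)(Cl)C/C=C(\C)CC/C=C(\C)CCC=C(C)C | intermediate
18 | Z-enone with C6 gem-dichloride, C3a/C4 silylene, C5 OTES | O=C(/C=C1/CO[Si](C(C)(C)C)(C(C)(C)C)O[C@H]1CO[Si](CC)(CC)CC)C(Cl)(Cl)C/C=C(\C)CC/C=C(\C)CCC=C(C)C | intermediate
19 | Z-enone with C6 gem-dichloride, C3a/C4 silylene, C5 OH | O=C(/C=C1/CO[Si](C(C)(C)C)(C(C)(C)C)O[C@H]1CO)C(Cl)(Cl)C/C=C(\C)CC/C=C(\C)CCC=C(C)C | intermediate
20 | (4R)-Z-enone aldehyde with C6 gem-dichloride and C3a/C4 silylene (key-step precursor) | O=C(/C=C1/CO[Si](C(C)(C)C)(C(C)(C)C)O[C@H]1C=O)C(Cl)(Cl)C/C=C(\C)CC/C=C(\C)CCC=C(C)C | intermediate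
21 | samarium(III) α-chloro dienolate of 20 (C1=C6 geometry undefined) | I[Sm](I)OC(/C=C1/CO[Si](C(C)(C)C)(C(C)(C)C)O[C@H]1C=O)=C(Cl)C/C=C(\C)CC/C=C(\C)CCC=C(C)C | intermediate
22 | samarium(III) (4R,5R,6S)-chloro aldolate, C5–O anti to C6–Cl and cis to C4–O | CC(C)(C)[Si]1(C(C)(C)C)OCC2=CC(=O)[C@](Cl)(C/C=C(\C)CC/C=C(\C)CCC=C(C)C)[C@H](O[Sm](I)I)[C@@H]2O1 | intermediate
23 | (4R,5R,6R)-C3a,C4-O-(di-tert-butylsilylene) deacetyl target (key-step product) | CC(C)(C)[Si]1(C(C)(C)C)OCC2=CC(=O)[C@]3(C/C=C(\C)CC/C=C(\C)CCC=C(C)C)O[C@@H]3[C@@H]2O1 | intermediate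
24 | deacetyl target diol | OCC1=CC(=O)[C@]2(C/C=C(\C)CC/C=C(\C)CCC=C(C)C)O[C@@H]2[C@@H]1O | intermediate
25 | CNP0184985.1 | CC(=O)OCC1=CC(=O)[C@]2(C/C=C(\C)CC/C=C(\C)CCC=C(C)C)O[C@@H]2[C@@H]1O | target

Total step count: 14. Longest linear sequence: 13 steps (steps 2–14 from L-erythrulose). Step 1 is the side branch that joins in step 9.

Steps most likely to fail

1. Step 12.
- What may go wrong: a second electron transfer to the monochloro aldolate, followed by β-elimination and aromatisation; reductive opening of the freshly formed oxirane; attack on the wrong aldehyde face; or proton transfer from C4–H to the enolate.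
- Fallback: it sets out from 19 and returns at 23.
- SmI2 (2 equiv) in THF–MeOH at −78 °C, the established reductive α-dehalogenation of ketones, should remove one chlorine and give the α-monochloro ketone alcohol F1 (both C6 epimers).
- Buffered Dess–Martin oxidation should give the α-chloro keto aldehyde F2.
- A classical base-mediated intramolecular Darzens condensation (LiHMDS, THF, −78 → 0 °C) should then close carbocycle and oxirane to 23.
- Reduction and C–C bond formation are thereby separated, and no reductant is present when the oxirane forms. The price is exposure of C4–H to base.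

2. Step 9.
- What may go wrong: loss of HCl from 4 toward the conjugated chlorodiene; decay of the carbenoid before the hindered Z-amide has reacted at the temperature the carbenoid tolerates; or γ-deprotonation of the amide.
- Fallback: it sets out from 15 and returns at 18.
- DIBAL-H (THF, −78 °C) should reduce the Weinreb amide to the Z-enal F3.
- Carbenoid 16 should add to this far more electrophilic and less hindered carbonyl at −95 °C, with a cold AcOH quench to prevent chloro-oxirane formation. This gives the dichloro carbinol F4 as an inconsequential C1 epimer mixture.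
- Dess–Martin oxidation should give 18.

3. Step 4.
- What may go wrong: poor geometric selectivity, with the ester ending trans to C4, or partial enolisation of the ketone toward C4.
- Fallback: it sets out from 7 and returns at 13, and it replaces the intermolecular olefination by a ring-forming one.
- Aqueous acetic acid should remove the acetonide and give 1-O-acetyl-L-erythrulose F5.
- TESCl and imidazole at low temperature should silylate only the primary C5 hydroxyl and give the α-hydroxy ketone F6.
- (Triphenylphosphoranylidene)ketene in warm toluene should acylate the C4 hydroxyl to the ester ylide F7.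
- F7 closes by intramolecular Wittig olefination onto the C3 ketone, so that the butenolide ring itself dictates the C1/C4 cis geometry.

Further compounds
F1 | step 12 | Z-enone alcohol with C6 monochloride (C6 epimers), C3a/C4 silylene | O=C(/C=C1/CO[Si](C(C)(C)C)(C(C)(C)C)O[C@H]1CO)C(Cl)C/C=C(\C)CC/C=C(\C)CCC=C(C)C
F2 | step 12 | Z-enone aldehyde with C6 monochloride (C6 epimers), C3a/C4 silylene | O=C(/C=C1/CO[Si](C(C)(C)C)(C(C)(C)C)O[C@H]1C=O)C(Cl)C/C=C(\C)CC/C=C(\C)CCC=C(C)C
F3 | step 9 | (2Z)-2-[(4R)-2,2-di-tert-butyl-4-(triethylsilyloxymethyl)-1,3,2-dioxasilinan-5-ylidene]acetaldehyde | O=C/C=C1/CO[Si](C(C)(C)C)(C(C)(C)C)O[C@H]1CO[Si](CC)(CC)CC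
F4 | step 9 | C1 carbinol corresponding to 18 (C1 epimers) | OC(/C=C1/CO[Si](C(C)(C)C)(C(C)(C)C)O[C@H]1CO[Si](CC)(CC)CC)C(Cl)(Cl)C/C=C(\C)CC/C=C(\C)CCC=C(C)C
F5 | step 4 | 1-O-acetyl-L-erythrulose | CC(=O)OCC(=O)[C@@H](O)CO
F6 | step 4 | 1-O-acetyl-4-O-triethylsilyl-L-erythrulose | CC(=O)OCC(=O)[C@@H](O)CO[Si](CC)(CC)CC
F7 | step 4 | C4-O-(triphenylphosphoranylidene)acetate of F6 | CC(=O)OCC(=O)[C@@H](OC(=O)C=P(c1ccccc1)(c1ccccc1)c1ccccc1)CO[Si](CC)(CC)CC
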